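## Analysis of the target

Hispidulin 4'-sulfate is a flavone: a benzo-γ-pyranone (rings A and C) with a 4-sulfooxyphenyl ring B on C2. Ring A is pentasubstituted, with OH on C5, OMe on C6, OH on C7, the ring oxygen O1 on C8a and the carbonyl carbon C4 on C4a; only C8 carries hydrogen. There is no stereocentre, so the whole difficulty is regiochemical.

- **Ring-A pattern.** The 5,6,7-pattern has an isomeric twin, the 5,7,8-pattern. Any closure of ring C at oxygen from an aryl ketone flanked by two ortho hydroxyls can give either, and acid interconverts them (Wessely–Moser rearrangement).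
- **Site of sulfation.** The sulfate must go to the 4'-oxygen, although the 7-OH is the most acidic hydroxyl and the 5-OH is chelated to C4=O.
- **Sensitive group.** The aryl sulfate monoester is ionic and acid-labile, so it has to come after the last acidic step and the final unmasking has to be neutral.
- **Feature used.** In ring A the ether oxygen O1 (on C8a) is para to the methoxy carbon C6. C5–O and C7–O, and likewise C4a and C8, are paired across the C6···C8a axis. Ring A without the C4 carbon is therefore mirror-symmetric.

## Retrosynthetic reasoning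

**Unmasking.** Target 17 is traced back to the sodium sulfate 15, in which O5 and O7 are benzyl-type ethers. Hydrogenolysis is one of the few deprotections an aryl sulfate salt tolerates. It leaves the salt 16, which needs only a proton.

**S–O bond.** 15 is cut at the sulfate S–O bond to phenol 14. In 14 the 4'-OH is the only free hydroxyl, so sulfation has no site selectivity to solve. 14 comes from the allyl ether 13; an allyl ether can be removed without touching benzyl-type ethers.

**C4–C4a bond (key disconnection).** Ring C of 13 is cut at the carbon–carbon bond C4–C4a and not at O1–C2. The precursor is the mixed anhydride 12 of the aryloxyacrylic acid 11, both generated in the flask from the tert-butyl ester 10. In 10 the O1–C2 bond already exists, so O1 is fixed para to the methoxy group before the ring is closed and the 5,7,8-isomer cannot arise. The aryloxy ring of 10 has two ortho carbons that are equivalent by the mirror plane, so an intramolecular acylation has only one possible outcome. The forward reaction must acylate a carbon flanked by two oxygen substituents, which is best done intramolecularly.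

**O1–C2 bond.** 10 is cut at the enol ether C–O bond into phenol 5 and alkynoate 9. The forward reaction is a conjugate addition of the phenoxide to the β-carbon of the ynoate. Ring B enters with its oxygen already distinguished from the ring-A oxygens.

**C8a–O bond.** Phenol 5 is traced through boronate 4 to the bis-ether 3, made from diol 1 and bromide 2. The C–H bond of 3 that lies para to the methoxy group is the only arene C–H without an ortho substituent, so a sterically governed C–H borylation picks it out; electrophilic substitution would attack ortho and para to the ethers, at the wrong carbon. Bromide 2 is chosen because every ring C–H of its aryl group lies between two substituents and is blind to the borylation catalyst, while the group is still removed by hydrogenolysis.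

**Ring-B fragment.** Alkynoate 9 is traced through the lithium acetylide 8 and the dibromoalkene 7 to aldehyde 6, a one-carbon homologation followed by carboxylation.

## Alternatives that were turned down

**Alternative 1:** The textbook route closes ring C at O1–C2.
- Disconnection: the 2-hydroxyacetophenone 1-[2,4-bis(benzyloxy)-6-hydroxy-3-methoxyphenyl]ethan-1-one A1 is condensed with aldehyde 6 to the chalcone (E)-3-[4-(allyloxy)phenyl]-1-[2,4-bis(benzyloxy)-6-hydroxy-3-methoxyphenyl]prop-2-en-1-one A2.
- Forward key step: oxidative cyclisation of A2 (I2, DMSO, heat), or the Baker–Venkataraman diketone variant.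
- Reason turned down: the classical entry to A1, acylation of 2-methoxybenzene-1,3,5-triol A3 followed by partial benzylation, has to tell apart two ortho hydroxyls, and a free second ortho hydroxyl opens the Wessely–Moser scrambling. Even if the A1 pattern is reached from the symmetric phenol 5 by ortho-acetylation, three steps are needed from 5 to the protected flavone instead of two. Each has a structural liability: Lewis-acid acetylation endangers the benzyl-type ether ortho to the new carbonyl, the aldol of a 2,6-dioxygenated acetophenone is slow, and the iodine step generates HI at high temperature next to allyl and benzyl-type ethers and an iodinatable C8. The key step makes only a C–O bond, and it is the route most chemists would draw first.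

**Alternative 2:** Three-component carbonylative annulation, forming C4a–C4, C4–C3 and O1–C2.
- Disconnection: the iodophenol 3,5-bis[(3,5-dimethylbenzyl)oxy]-2-iodo-4-methoxyphenol A4 (from 5), the alkyne tert-butyl(4-ethynylphenoxy)dimethylsilane A5 and CO.
- Forward key step: carbonylative Sonogashira coupling (PdCl2(PPh3)2, CO, amine) and 6-endo closure of the ynone at oxygen.
- Reason turned down: the C–I bond of A4 sits between two oxygen substituents on a very electron-rich ring, so oxidative addition is slow and the direct, non-carbonylative coupling to a benzofuran competes. The final closure is again at oxygen and competes with 5-exo closure to an aurone. Iodination of 5 and a silyl group that must survive amine and CO add steps, so nothing is saved.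

**Alternative 3:** C2–C1' bond by oxidative coupling.
- Disconnection: the chromone 5,7-bis[(3,5-dimethylbenzyl)oxy]-6-methoxy-4H-chromen-4-one A6 and the boronic acid {4-[(tert-butyldimethylsilyl)oxy]phenyl}boronic acid A7.
- Forward key step: oxidative Heck arylation of A6 at C2 with A7 under divalent palladium catalysis (Pd(OAc)2, oxidant).
- Reason turned down: A6 already contains ring C, so the hardest ring must be built anyway before the key step, which then adds only an aryl group. A 5,7-dialkoxychromone is a poor acceptor, conjugate addition gives flavanone that must be re-oxidised, and boronic acid homocoupling competes. The route is longer.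

Key step: step 6

Remarks on the chemistry:
- The target is taken as the free hydrogen sulfate as drawn. It is formed in step 9 by protonation of its sodium salt 16 at 0 °C and should be lyophilised at once; the sodium salt is the storable form.
- Compound 10 is drawn as the Z isomer. Any E isomer formed with it is carried on, because step 6 equilibrates the two.

## Route

Step 1
Reactants: 1 2-methoxybenzene-1,3-diol; 2 1-(bromomethyl)-3,5-dimethylbenzene
Product: 3 1,3-bis[(3,5-dimethylbenzyl)oxy]-2-methoxybenzene
Conditions: K2CO3, 2 (2.2 equiv), DMF, 60 °C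
Reagents that add atoms: none
Why: Williamson ether synthesis on both phenols; the 3,5-dimethylbenzyl group is hydrogenolysable like benzyl, but all its ring C–H bonds lie between two substituents and should be inert in step 2.

Step 2
Reactants: 3 1,3-bis[(3,5-dimethylbenzyl)oxy]-2-methoxybenzene
Product: 5 3,5-bis[(3,5-dimethylbenzyl)oxy]-4-methoxyphenol, via aryl pinacol boronate 4 (not isolated)
Conditions: [Ir(OMe)(cod)]2 (cat.), 4,4'-di-tert-butyl-2,2'-bipyridine, B2pin2 (1.0 equiv), THF, 80 °C; then 30% aq. H2O2, 1 M NaOH, THF, 0 °C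
Reagents that add atoms: bis(pinacolato)diboron CC1(C)OB(OC1(C)C)B1OC(C)(C)C(C)(C)O1 (boron group of intermediate 4); hydrogen peroxide OO (phenol oxygen of 5)
Why: Sterically controlled iridium-catalysed arene C–H borylation should take the only C–H without an ortho substituent, the one para to the methoxy group; oxidation of the boronate in the same flask gives the C2v-symmetric phenol.

Step 3
Reactants: 6 4-(allyloxy)benzaldehyde
Product: 7 1-(allyloxy)-4-(2,2-dibromovinyl)benzene
Conditions: CBr4, PPh3, CH2Cl2, 0 °C
Reagents that add atoms: carbon tetrabromide BrC(Br)(Br)Br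
Why: First stage of the Corey–Fuchs homologation (Wittig-type dibromo-olefination of the aldehyde); the allyl ether is inert.

Step 4
Reactants: 7 1-(allyloxy)-4-(2,2-dibromovinyl)benzene
Product: 9 tert-butyl 3-[4-(allyloxy)phenyl]prop-2-ynoate, via lithium acetylide 8 (not isolated)
Conditions: n-BuLi (2.1 equiv), THF, −78 °C; then Boc2O, −78 → 0 °C
Reagents that add atoms: di-tert-butyl dicarbonate CC(C)(C)OC(=O)OC(=O)OC(C)(C)C; n-butyllithium [Li]CCCC (lithium of intermediate 8)
Why: Second stage of the Corey–Fuchs reaction (bromine–lithium exchange and Fritsch–Buttenberg–Wiechell rearrangement) gives the lithium acetylide, which is acylated by the dicarbonate to the tert-butyl ynoate.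

Step 5
Reactants: 5 3,5-bis[(3,5-dimethylbenzyl)oxy]-4-methoxyphenol; 9 tert-butyl 3-[4-(allyloxy)phenyl]prop-2-ynoate
Product: 10 tert-butyl (Z)-3-[4-(allyloxy)phenyl]-3-{3,5-bis[(3,5-dimethylbenzyl)oxy]-4-methoxyphenoxy}prop-2-enoate
Conditions: K2CO3, DMF, 90 °C, argon
Reagents that add atoms: none
Why: Base-mediated oxa-Michael addition of the unhindered phenoxide to the β-carbon of the aryl ynoate forms the O1–C2 bond; anti addition places the aryloxy group cis to the ester (Z).

Step 6
Reactants: 10 tert-butyl (Z)-3-[4-(allyloxy)phenyl]-3-{3,5-bis[(3,5-dimethylbenzyl)oxy]-4-methoxyphenoxy}prop-2-enoate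
Product: 13 2-[4-(allyloxy)phenyl]-5,7-bis[(3,5-dimethylbenzyl)oxy]-6-methoxy-4H-chromen-4-one, via acrylic acid 11 (not isolated), via mixed anhydride 12 (not isolated)
Conditions: TFA–CH2Cl2 (1:4), 0 → 23 °C; then TFAA (3 equiv), 0 → 23 °C; aq. NaHCO3 work-up
Reagents that add atoms: trifluoroacetic anhydride O=C(OC(=O)C(F)(F)F)C(F)(F)F (trifluoroacetyl group of intermediate 12 only; no atoms stay in 13)
Why: Intramolecular Friedel–Crafts acylation of a 3-aryloxycinnamic acid, the known carbon–carbon closure of flavones, run here under mixed-anhydride activation. TFA ionises the tert-butyl ester to acid 11 with loss of 2-methylpropene, and TFAA turns 11 into mixed anhydride 12, which acylates the aryloxy ring directly or through its acylium ion, stabilised by the β-aryloxy oxygen. Ring C closes in a six-membered mode (6-exo-trig at the anhydride carbonyl) by attack of a ring-A carbon ortho to the ether oxygen, forming C4–C4a; loss of a proton restores the arene, and no stereocentre is formed. The attacking carbon has one benzyl-type ether ortho and one para besides the ortho vinyl ether oxygen, a phloroglucinol-type position, so anhydride activation should suffice and no metal Lewis acid that would strip the ethers is needed. Regioselectivity is secured by the substrate: the two ortho carbons are equivalent through the mirror plane of the aryloxy ring, and since O1–C2 exists before ring closure the 5,7,8-isomer cannot form. Only the Z isomer can reach the ring, but protonation of the push–pull enol ether at the α-carbon gives a cation at the β-carbon stabilised by the aryloxy oxygen and the 4-allyloxyphenyl ring, about which the bond rotates, so E material is funnelled through Z. The competing five-membered closure onto ring B (an indenone) is disfavoured because that carbon is meta to the allyloxy group and the ring would be strained. The allyl ether and the benzyl-type ethers should tolerate the short exposure to TFA at or below room temperature.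

Step 7
Reactants: 13 2-[4-(allyloxy)phenyl]-5,7-bis[(3,5-dimethylbenzyl)oxy]-6-methoxy-4H-chromen-4-one
Product: 14 5,7-bis[(3,5-dimethylbenzyl)oxy]-2-(4-hydroxyphenyl)-6-methoxy-4H-chromen-4-one
Conditions: Pd(PPh3)4 (cat.), K2CO3, MeOH–THF, 23 °C
Reagents that add atoms: none
Why: Tsuji–Trost-type deallylation: zerovalent palladium ionises the allyl aryl ether to a π-allyl complex, the 4'-phenoxide conjugated to the chromone being a good leaving group, and methanol captures the allyl group; the benzyl-type ethers are untouched.

Step 8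
Reactants: 14 5,7-bis[(3,5-dimethylbenzyl)oxy]-2-(4-hydroxyphenyl)-6-methoxy-4H-chromen-4-one
Product: 15 sodium 4-{5,7-bis[(3,5-dimethylbenzyl)oxy]-6-methoxy-4-oxo-4H-chromen-2-yl}phenyl sulfate
Conditions: SO3·pyridine (4 equiv), pyridine, 40 °C; then aq. NaHCO3; C18 or Sephadex LH-20
Reagents that add atoms: sulfur trioxide pyridine complex [O-]S(=O)(=O)[n+]1ccccc1; sodium hydrogen carbonate [Na+].OC([O-])=O
Why: O-sulfonation of the only free hydroxyl by a sulfur trioxide–amine complex; all acidic steps lie behind, and the sulfate is kept as its sodium salt.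

Step 9
Reactants: 15 sodium 4-{5,7-bis[(3,5-dimethylbenzyl)oxy]-6-methoxy-4-oxo-4H-chromen-2-yl}phenyl sulfate
Product: 17 4-(5,7-dihydroxy-6-methoxy-4-oxo-4H-chromen-2-yl)phenyl hydrogen sulfate (hispidulin 4'-sulfate), via sodium salt 16 (not isolated)
Conditions: H2 (1 atm), Pd/C, MeOH–THF–H2O, 23 °C; filter; then aq. HCl (1.0 equiv), 0 °C, C18 desalting, lyophilise
Reagents that add atoms: none
Why: Catalytic hydrogenolysis of the two benzyl-type aryl ethers, a standard unmasking in the presence of aryl sulfate salts that should leave the flavone C2=C3 bond intact at one atmosphere; protonation of salt 16 then gives the hydrogen sulfate.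

## Compound list

1 | 2-methoxybenzene-1,3-diol (2-methoxyresorcinol) | COc1c(O)cccc1O | starting material
2 | 1-(bromomethyl)-3,5-dimethylbenzene (3,5-dimethylbenzyl bromide) | Cc1cc(C)cc(CBr)c1 | starting material
3 | 1,3-bis[(3,5-dimethylbenzyl)oxy]-2-methoxybenzene | COc1c(OCc2cc(C)cc(C)c2)cccc1OCc1cc(C)cc(C)c1 | intermediate
4 | 2-{3,5-bis[(3,5-dimethylbenzyl)oxy]-4-methoxyphenyl}-4,4,5,5-tetramethyl-1,3,2-dioxaborolane | COc1c(OCc2cc(C)cc(C)c2)cc(B2OC(C)(C)C(C)(C)O2)cc1OCc1cc(C)cc(C)c1 | intermediate (not isolated)
5 | 3,5-bis[(3,5-dimethylbenzyl)oxy]-4-methoxyphenol | COc1c(OCc2cc(C)cc(C)c2)cc(O)cc1OCc1cc(C)cc(C)c1 | intermediate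
6 | 4-(allyloxy)benzaldehyde | C=CCOc1ccc(C=O)cc1 | starting material
7 | 1-(allyloxy)-4-(2,2-dibromovinyl)benzene | C=CCOc1ccc(C=C(Br)Br)cc1 | intermediate
8 | lithium [4-(allyloxy)phenyl]acetylide | [Li]C#Cc1ccc(OCC=C)cc1 | intermediate (not isolated)
9 | tert-butyl 3-[4-(allyloxy)phenyl]prop-2-ynoate | C=CCOc1ccc(C#CC(=O)OC(C)(C)C)cc1 | intermediate
10 | tert-butyl (Z)-3-[4-(allyloxy)phenyl]-3-{3,5-bis[(3,5-dimethylbenzyl)oxy]-4-methoxyphenoxy}prop-2-enoate | CC(C)(C)OC(=O)/C=C(\Oc1cc(OCc2cc(C)cc(C)c2)c(OC)c(OCc2cc(C)cc(C)c2)c1)c1ccc(OCC=C)cc1 | intermediate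
11 | (Z)-3-[4-(allyloxy)phenyl]-3-{3,5-bis[(3,5-dimethylbenzyl)oxy]-4-methoxyphenoxy}prop-2-enoic acid | OC(=O)/C=C(\Oc1cc(OCc2cc(C)cc(C)c2)c(OC)c(OCc2cc(C)cc(C)c2)c1)c1ccc(OCC=C)cc1 | intermediate (not isolated)
12 | (Z)-3-[4-(allyloxy)phenyl]-3-{3,5-bis[(3,5-dimethylbenzyl)oxy]-4-methoxyphenoxy}prop-2-enoic trifluoroacetic anhydride | O=C(OC(=O)C(F)(F)F)/C=C(\Oc1cc(OCc2cc(C)cc(C)c2)c(OC)c(OCc2cc(C)cc(C)c2)c1)c1ccc(OCC=C)cc1 | intermediate (not isolated)
13 | 2-[4-(allyloxy)phenyl]-5,7-bis[(3,5-dimethylbenzyl)oxy]-6-methoxy-4H-chromen-4-one | COc1c(OCc2cc(C)cc(C)c2)cc2oc(-c3ccc(OCC=C)cc3)cc(=O)c2c1OCc1cc(C)cc(C)c1 | intermediate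
14 | 5,7-bis[(3,5-dimethylbenzyl)oxy]-2-(4-hydroxyphenyl)-6-methoxy-4H-chromen-4-one | COc1c(OCc2cc(C)cc(C)c2)cc2oc(-c3ccc(O)cc3)cc(=O)c2c1OCc1cc(C)cc(C)c1 | intermediate
15 | sodium 4-{5,7-bis[(3,5-dimethylbenzyl)oxy]-6-methoxy-4-oxo-4H-chromen-2-yl}phenyl sulfate | COc1c(OCc2cc(C)cc(C)c2)cc2oc(-c3ccc(OS(=O)(=O)[O-])cc3)cc(=O)c2c1OCc1cc(C)cc(C)c1.[Na+] | intermediate
16 | sodium 4-(5,7-dihydroxy-6-methoxy-4-oxo-4H-chromen-2-yl)phenyl sulfate | COc1c(O)cc2oc(-c3ccc(OS(=O)(=O)[O-])cc3)cc(=O)c2c1O.[Na+] | intermediate (not isolated)
17 | 4-(5,7-dihydroxy-6-methoxy-4-oxo-4H-chromen-2-yl)phenyl hydrogen sulfate (hispidulin 4'-sulfate) | COc1c(O)cc2oc(-c3ccc(OS(=O)(=O)O)cc3)cc(=O)c2c1O | target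

## Step count and risk

Total step count: 9. Longest linear sequence: 7 steps (steps 1, 2, 5, 6, 7, 8, 9; the ring-B branch, steps 3 and 4, joins at step 5).

**Step 6 (key step).** The most likely failure is competition between ring closure and acid-induced loss of a benzyl-type ether, above all the one that ends up next to the new carbonyl. Trifluoroacetylation of the electron-rich ring and slow funnelling of the E isomer through Z are further possibilities. The fallback gives up the carbon–carbon closure and sets out from phenol 5 and aldehyde 6. Phenol 5 is C-acetylated at one of its two equivalent ortho carbons (Ac2O, BF3·OEt2, or O-acetylation and TiCl4-mediated Fries rearrangement) to 1-{6-hydroxy-2,4-bis[(3,5-dimethylbenzyl)oxy]-3-methoxyphenyl}ethan-1-one F1. Claisen–Schmidt condensation of F1 with 6 (KOH, EtOH) should give (E)-3-[4-(allyloxy)phenyl]-1-{6-hydroxy-2,4-bis[(3,5-dimethylbenzyl)oxy]-3-methoxyphenyl}prop-2-en-1-one F2. Oxidative cyclisation of F2 (cat. I2, DMSO, 120 °C) comes back to the route at 13.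

**Step 5.** The conjugate addition may be sluggish, because the 4-allyloxyphenyl group makes the ynoate a weak acceptor, and forcing it invites base-induced decomposition. The fallback raises the acceptor strength by changing the oxidation level. It sets out from dibromoalkene 7 and phenol 5. 7 is converted as in step 4 into acetylide 8, which is formylated with DMF to 3-[4-(allyloxy)phenyl]prop-2-ynal F3. Phenol 5 should add to F3 at 23 °C under catalytic DABCO to give (Z)-3-[4-(allyloxy)phenyl]-3-{3,5-bis[(3,5-dimethylbenzyl)oxy]-4-methoxyphenoxy}prop-2-enal F4. Pinnick oxidation (NaClO2, NaH2PO4, 2-methyl-2-butene) comes back to the route at acid 11, which is then cyclised with TFAA as in the second stage of step 6.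

**Step 2.** The electron-rich arene may borylate slowly, and the electron-rich phenol may be over-oxidised during the peroxide treatment. The fallback brings in the oxygen by Dakin chemistry. It sets out from bromide 2 and commercial methyl 3,5-dihydroxy-4-methoxybenzoate F5. Alkylation of F5 with 2 (K2CO3, DMF) gives methyl 3,5-bis[(3,5-dimethylbenzyl)oxy]-4-methoxybenzoate F6. Reduction (LiAlH4, THF) gives {3,5-bis[(3,5-dimethylbenzyl)oxy]-4-methoxyphenyl}methanol F7, and oxidation (MnO2, CH2Cl2) gives 3,5-bis[(3,5-dimethylbenzyl)oxy]-4-methoxybenzaldehyde F8. Baeyer–Villiger oxidation (mCPBA, CH2Cl2) gives 3,5-bis[(3,5-dimethylbenzyl)oxy]-4-methoxyphenyl formate F9, whose methanolysis (K2CO3, MeOH) comes back to the route at 5.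

**Step 8.** Sulfation of the weakly nucleophilic 4'-phenol may stay incomplete, and sulfate may be lost during purification of the salt. The fallback carries the sulfate as a neutral diester that can be chromatographed on silica. It sets out from 14. Treatment with 2,2,2-trichloroethyl chlorosulfate (Et3N, DMAP, THF) gives 4-{5,7-bis[(3,5-dimethylbenzyl)oxy]-6-methoxy-4-oxo-4H-chromen-2-yl}phenyl 2,2,2-trichloroethyl sulfate F10. Reductive cleavage of the trichloroethyl group (Zn, HCO2NH4, MeOH) and exchange to the sodium form come back to the route at 15.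

## Further compounds

F1 | step 6 | 1-{6-hydroxy-2,4-bis[(3,5-dimethylbenzyl)oxy]-3-methoxyphenyl}ethan-1-one | CC(=O)c1c(O)cc(OCc2cc(C)cc(C)c2)c(OC)c1OCc1cc(C)cc(C)c1
F2 | step 6 | (E)-3-[4-(allyloxy)phenyl]-1-{6-hydroxy-2,4-bis[(3,5-dimethylbenzyl)oxy]-3-methoxyphenyl}prop-2-en-1-one | O=C(/C=C/c1ccc(OCC=C)cc1)c1c(O)cc(OCc2cc(C)cc(C)c2)c(OC)c1OCc1cc(C)cc(C)c1
F3 | step 5 | 3-[4-(allyloxy)phenyl]prop-2-ynal | C=CCOc1ccc(C#CC=O)cc1
F4 | step 5 | (Z)-3-[4-(allyloxy)phenyl]-3-{3,5-bis[(3,5-dimethylbenzyl)oxy]-4-methoxyphenoxy}prop-2-enal | O=C/C=C(\Oc1cc(OCc2cc(C)cc(C)c2)c(OC)c(OCc2cc(C)cc(C)c2)c1)c1ccc(OCC=C)cc1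
F5 | step 2 | methyl 3,5-dihydroxy-4-methoxybenzoate | COC(=O)c1cc(O)c(OC)c(O)c1
F6 | step 2 | methyl 3,5-bis[(3,5-dimethylbenzyl)oxy]-4-methoxybenzoate | COC(=O)c1cc(OCc2cc(C)cc(C)c2)c(OC)c(OCc2cc(C)cc(C)c2)c1
F7 | step 2 | {3,5-bis[(3,5-dimethylbenzyl)oxy]-4-methoxyphenyl}methanol | OCc1cc(OCc2cc(C)cc(C)c2)c(OC)c(OCc2cc(C)cc(C)c2)c1
F8 | step 2 | 3,5-bis[(3,5-dimethylbenzyl)oxy]-4-methoxybenzaldehyde | O=Cc1cc(OCc2cc(C)cc(C)c2)c(OC)c(OCc2cc(C)cc(C)c2)c1
F9 | step 2 | 3,5-bis[(3,5-dimethylbenzyl)oxy]-4-methoxyphenyl formate | O=COc1cc(OCc2cc(C)cc(C)c2)c(OC)c(OCc2cc(C)cc(C)c2)c1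
F10 | step 8 | 4-{5,7-bis[(3,5-dimethylbenzyl)oxy]-6-methoxy-4-oxo-4H-chromen-2-yl}phenyl 2,2,2-trichloroethyl sulfate | COc1c(OCc2cc(C)cc(C)c2)cc2oc(-c3ccc(OS(=O)(=O)OCC(Cl)(Cl)Cl)cc3)cc(=O)c2c1OCc1cc(C)cc(C)c1
A1 | alternative 1 | 1-[2,4-bis(benzyloxy)-6-hydroxy-3-methoxyphenyl]ethan-1-one | CC(=O)c1c(O)cc(OCc2ccccc2)c(OC)c1OCc1ccccc1
A2 | alternative 1 | (E)-3-[4-(allyloxy)phenyl]-1-[2,4-bis(benzyloxy)-6-hydroxy-3-methoxyphenyl]prop-2-en-1-one | O=C(/C=C/c1ccc(OCC=C)cc1)c1c(O)cc(OCc2ccccc2)c(OC)c1OCc1ccccc1
A3 | alternative 1 | 2-methoxybenzene-1,3,5-triol | COc1c(O)cc(O)cc1O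
A4 | alternative 2 | 3,5-bis[(3,5-dimethylbenzyl)oxy]-2-iodo-4-methoxyphenol | COc1c(OCc2cc(C)cc(C)c2)cc(O)c(I)c1OCc1cc(C)cc(C)c1
A5 | alternative 2 | tert-butyl(4-ethynylphenoxy)dimethylsilane | CC(C)(C)[Si](C)(C)Oc1ccc(C#C)cc1
A6 | alternative 3 | 5,7-bis[(3,5-dimethylbenzyl)oxy]-6-methoxy-4H-chromen-4-one | COc1c(OCc2cc(C)cc(C)c2)cc2occc(=O)c2c1OCc1cc(C)cc(C)c1
A7 | alternative 3 | {4-[(tert-butyldimethylsilyl)oxy]phenyl}boronic acid | CC(C)(C)[Si](C)(C)Oc1ccc(B(O)O)cc1
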